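**Retrosynthetic overview**

1. Target numbering (2H-chromene): ring B = O1–C2(Me)–C3(Me)–C4(=O)–C4a=C8a; ring A = C4a–C5(OH)=C6[CH(Ph)CH2CO2H]–C7(=O)–C8(prenyl)(lavandulyl)–C8a.
2. Enabling feature: ring B is a β-alkoxy ketone (O1–C2 lies β to the C4 carbonyl, and O1 sits on C8a next to the acyl-bearing C4a), so a retro-oxa-Michael step opens it to an (E)-2-methylbut-2-enoyl (tigloyl) group on C4a. Closing the side-chain CO2H onto the C5 oxygen as a temporary δ-lactone (the lactone ring of a 4-phenyl-3,4-dihydrocoumarin) leaves the C8a oxygen as the only one that can add.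
3. C8 quaternary centre: dearomative asymmetric Tsuji–Trost prenylation of the phloroglucinol-type ring. Lavandulyl group: Negishi coupling of an aryl iodide with (S)-lavandulylzinc iodide, whose stereocentre comes from an oxazolidinone-controlled deconjugative prenylation.
4. Benzylic centre: Rh-catalysed asymmetric 1,4-addition of PhB(OH)2 to an 8-tigloylcoumarin made by Friedel–Crafts acylation of 5,7-dihydroxycoumarin.
5. Ring order: ring A, the phenyl ring and the lactone ring are bought with the starting materials; ring B is the only ring made and is closed last; the lactone is opened in the final step.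

Key step: step 13

Remark: compound 21 and the target are β-triketones and are drawn as single enol tautomers; the tautomers interconvert.
Remark: the antipodes of the ligand in step 9 and of the alkaloid in step 13 are assigned by analogy with the closest model reactions and would be confirmed on the first run; the mirror-image ligand (or quinidine) is the remedy if the sense is opposite. In step 12 the ligand enantiomer is chosen to deliver 21, and the sense would likewise be confirmed on the first run.

**Route**

Step 1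
Reactants: 1 (S)-4-benzyl-1,3-oxazolidin-2-one; 2 3-methylbut-2-enoyl chloride
Product: 3 (S)-4-benzyl-3-(3-methylbut-2-enoyl)-1,3-oxazolidin-2-one
Conditions: n-BuLi, THF, −78 °C; then 2, −78 → 0 °C
Reagents that add atoms: none
Why: N-acylation of the lithiated oxazolidinone by the acid chloride (standard loading of an oxazolidinone auxiliary); no stereocentre is formed.

Step 2
Reactants: 3 (S)-4-benzyl-3-(3-methylbut-2-enoyl)-1,3-oxazolidin-2-one; 4 1-bromo-3-methylbut-2-ene (prenyl bromide)
Product: 5 (S)-4-benzyl-3-[(2S)-5-methyl-2-(prop-1-en-2-yl)hex-4-enoyl]-1,3-oxazolidin-2-one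
Conditions: NaN(SiMe3)2, THF, −78 °C; then 4, −78 → −30 °C
Reagents that add atoms: none
Why: Deconjugative α-alkylation of an N-enoyl oxazolidinone (auxiliary-controlled enolate alkylation): γ-deprotonation gives the sodium-chelated Z(O)-dienolate, which prenyl bromide should attack at the α-carbon on the face opposite the benzyl group, setting the (2S) centre that becomes the lavandulyl stereocentre.

Step 3
Reactants: 5 (S)-4-benzyl-3-[(2S)-5-methyl-2-(prop-1-en-2-yl)hex-4-enoyl]-1,3-oxazolidin-2-one
Product: 6 (S)-lavandulol [(2S)-5-methyl-2-(prop-1-en-2-yl)hex-4-en-1-ol]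
Conditions: LiBH4, H2O (1 equiv), Et2O, 0 °C
Reagents that add atoms: none
Why: Reductive cleavage of the N-acyl oxazolidinone by hydride gives the primary alcohol and releases the auxiliary; the α-stereocentre is not enolised under these conditions.

Step 4
Reactants: 6 (S)-lavandulol
Product: 7 (S)-lavandulyl iodide [(3S)-3-(iodomethyl)-2,6-dimethylhepta-1,5-diene]
Conditions: PPh3, I2, imidazole, CH2Cl2, 0 °C → rt
Reagents that add atoms: iodine, II
Why: Appel-type iodination of a primary, non-allylic alcohol by SN2 displacement of the oxyphosphonium group; the stereocentre is β to the reacting carbon and is not touched.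

Step 5
Reactants: 8 5,7-dihydroxy-2H-chromen-2-one (5,7-dihydroxycoumarin); 9 (E)-2-methylbut-2-enoyl chloride (tigloyl chloride)
Product: 10 5,7-dihydroxy-8-[(E)-2-methylbut-2-enoyl]-2H-chromen-2-one
Conditions: AlCl3, PhNO2, 5 °C → rt; aq. HCl work-up
Reagents that add atoms: none
Why: Friedel–Crafts C-acylation of the phloroglucinol-type ring at C8 (ortho to the C7 hydroxyl and para to the C5 hydroxyl, the position at which 5,7-dihydroxycoumarins are acylated) should give the hydrogen-bonded tigloyl phenol; no stereocentre is formed.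

Step 6
Reactants: 10 5,7-dihydroxy-8-[(E)-2-methylbut-2-enoyl]-2H-chromen-2-one
Product: 11 5,7-dihydroxy-6-iodo-8-[(E)-2-methylbut-2-enoyl]-2H-chromen-2-one
Conditions: NIS, MeCN, 0 °C
Reagents that add atoms: N-iodosuccinimide, O=C1CCC(=O)N1I
Why: Electrophilic aromatic iodination at C6, the only free position of the benzene ring and the one flanked by two hydroxyl groups; the electron-poor enone does not react.

Step 7
Reactants: 11 5,7-dihydroxy-6-iodo-8-[(E)-2-methylbut-2-enoyl]-2H-chromen-2-one
Product: 12 6-iodo-5,7-bis(methoxymethoxy)-8-[(E)-2-methylbut-2-enoyl]-2H-chromen-2-one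
Conditions: MOMCl, iPr2NEt, CH2Cl2, 0 °C → rt
Reagents that add atoms: chloromethyl methyl ether, COCCl
Why: O-alkylation of both phenols (Williamson-type etherification) removes the acidic protons before the organozinc step and keeps the C7 oxygen from adding to the tigloyl group until it is wanted.

Step 8
Reactants: 7 (S)-lavandulyl iodide; 12 6-iodo-5,7-bis(methoxymethoxy)-8-[(E)-2-methylbut-2-enoyl]-2H-chromen-2-one
Product: 14 5,7-bis(methoxymethoxy)-6-[(2R)-5-methyl-2-(prop-1-en-2-yl)hex-4-en-1-yl]-8-[(E)-2-methylbut-2-enoyl]-2H-chromen-2-one, via lavandulylzinc iodide 13 (not isolated)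
Conditions: Zn dust, LiCl, THF, 40 °C (7 → 13); then 12, Pd(OAc)2 (3 mol %), SPhos (6 mol %), THF, 50 °C
Reagents that add atoms: none
Why: Negishi sp3–sp2 cross-coupling: LiCl-assisted zinc insertion into the primary iodide and a bulky biarylphosphine–palladium catalyst should tolerate the two ortho substituents of 12 and outpace β-hydride elimination, and the stereocentre β to zinc is not touched (its descriptor changes from S to R only through the priority rules).

Step 9
Reactants: 14 5,7-bis(methoxymethoxy)-6-[(2R)-lavandulyl]-8-tigloyl-2H-chromen-2-one; 15 phenylboronic acid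
Product: 16 (4R)-5,7-bis(methoxymethoxy)-6-[(2R)-5-methyl-2-(prop-1-en-2-yl)hex-4-en-1-yl]-8-[(E)-2-methylbut-2-enoyl]-4-phenyl-3,4-dihydro-2H-chromen-2-one
Conditions: Rh(acac)(C2H4)2 (3 mol %), (R)-SEGPHOS (3.3 mol %), 1,4-dioxane/H2O 10:1, 60 °C
Reagents that add atoms: none
Why: Hayashi–Miyaura reaction (Rh-catalysed asymmetric 1,4-addition of an arylboronic acid to a coumarin): the phenyl–rhodium–bisphosphine species should insert the C3=C4 bond on the face selected by the ligand, setting the (4R) benzylic centre, while the α,β-disubstituted tigloyl enone and the isolated alkenes are much poorer acceptors.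

Step 10
Reactants: 16 (4R)-5,7-bis(methoxymethoxy)-6-[(2R)-lavandulyl]-8-tigloyl-4-phenyl-3,4-dihydro-2H-chromen-2-one
Product: 17 (4R)-5,7-dihydroxy-6-[(2R)-5-methyl-2-(prop-1-en-2-yl)hex-4-en-1-yl]-8-[(E)-2-methylbut-2-enoyl]-4-phenyl-3,4-dihydro-2H-chromen-2-one
Conditions: Me3SiOTf, 2,2'-bipyridyl, CH2Cl2, 0 °C → rt; then H2O
Reagents that add atoms: none
Why: Silyl triflate/bipyridyl cleavage of aryl MOM ethers (acetal cleavage through the aryl silyl ethers) works without protic acid, so the phenols should not add to the prenyl-type alkenes and the tigloyl phenol should not cyclise.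

Step 11
Reactants: 18 3-methylbut-2-en-1-ol (prenol); 19 di-tert-butyl dicarbonate
Product: 20 tert-butyl 3-methylbut-2-en-1-yl carbonate
Conditions: DMAP (10 mol %), CH2Cl2, 0 °C → rt
Reagents that add atoms: none
Why: DMAP-catalysed O-acylation of the primary allylic alcohol by the dicarbonate gives the carbonate that serves as π-prenyl precursor and internal base source; no stereocentre is formed.

Step 12
Reactants: 17 (4R)-5,7-dihydroxy-6-[(2R)-lavandulyl]-8-tigloyl-4-phenyl-3,4-dihydro-2H-chromen-2-one; 20 tert-butyl 3-methylbut-2-en-1-yl carbonate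
Product: 21 (4R,6S)-7-hydroxy-6-[(2R)-5-methyl-2-(prop-1-en-2-yl)hex-4-en-1-yl]-6-(3-methylbut-2-en-1-yl)-8-[(E)-2-methylbut-2-enoyl]-4-phenyl-3,4-dihydro-2H-chromene-2,5(6H)-dione
Conditions: Pd2(dba)3·CHCl3 (2.5 mol %), trans-N,N'-bis[2-(diphenylphosphino)benzoyl]cyclohexane-1,2-diamine (7.5 mol %, the enantiomer that furnishes the 6S centre), toluene, rt
Reagents that add atoms: none
Why: Tsuji–Trost asymmetric allylic alkylation with dearomatisation: zerovalent palladium ionises 20, the tert-butoxide released deprotonates the more acidic C5 phenol (para to the acyl group) while the C7 hydroxyl stays chelated to the tigloyl carbonyl, and the phenoxide should attack the unsubstituted terminus of the π-prenyl cation through C6 (the ring carbon flanked by two oxygens) inside the chiral pocket of the diamide–bisphosphine ligand, which selects the C6 face and sets the (6S) quaternary centre by reagent control (closest models: Pd-catalysed allylic dearomatisation of 1-substituted 2-naphthols and linear-selective asymmetric prenylation of oxindoles), any reversible O-prenylation being corrected by re-ionisation.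

Step 13
Reactants: 21 (4R,6S)-7-hydroxy-6-[(2R)-lavandulyl]-6-(3-methylbut-2-en-1-yl)-8-tigloyl-4-phenyl-3,4-dihydro-2H-chromene-2,5(6H)-dione
Product: 22 (4R,6S,8R,9S)-8,9-dimethyl-6-[(2R)-5-methyl-2-(prop-1-en-2-yl)hex-4-en-1-yl]-6-(3-methylbut-2-en-1-yl)-4-phenyl-3,4,8,9-tetrahydropyrano[2,3-f]chromene-2,5,10(6H)-trione (the target with its CO2H closed as δ-lactone on the C5 enol oxygen)
Conditions: (−)-quinine (20 mol %), PhCl, 15 °C
Reagents that add atoms: none
Why: Quinine should act as a bifunctional Brønsted base and hydrogen-bond donor: its quinuclidine nitrogen takes up the acidic enol proton on the C8a oxygen (target numbering), its C9 hydroxyl binds the tigloyl carbonyl, and the enolate oxygen adds to the β-carbon of the (E)-enone in an intramolecular oxa-Michael addition; the closest known reaction types are the quinine-catalysed cyclisation of o-tigloylphenols to cis-2,3-dimethylchroman-4-ones and the base-catalysed cyclisation of 2-enoyl-1,3-dione enols to dihydropyranones. Ring B is closed in the 6-endo-trig mode. The C2 stereocentre (R) is set by the catalyst, which selects the enone face within the ion pair, and the C3 stereocentre (S) is set by substrate control, because the ring enol formed by the addition is protonated at C3 on the face anti to the new pseudoaxial C2 methyl group, which gives the cis-dimethyl (kinetic) product. The step needs regioselectivity between the two oxygen atoms that flank C4a, and this is secured by the temporary lactone, which keeps the C5 oxygen acylated so that only the C8a oxygen is nucleophilic, while the tautomeric hydroxyl on C7 cannot reach the enone. It also needs kinetic control of the cis/trans ratio, which the weak amine base and the low temperature should provide, and the unactivated prenyl and lavandulyl alkenes are not electrophiles under these conditions.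

Step 14
Reactants: 22 δ-lactone of the target
Product: 23 (3R)-3-[(2R,3S,8S)-5-hydroxy-2,3-dimethyl-8-[(2R)-5-methyl-2-(prop-1-en-2-yl)hex-4-en-1-yl]-8-(3-methylbut-2-en-1-yl)-4,7-dioxo-3,4,7,8-tetrahydro-2H-chromen-6-yl]-3-phenylpropanoic acid (target, CNP0150579.4)
Conditions: LiOH, THF/H2O 3:1, 0 °C; then 1 M HCl to pH 3
Reagents that add atoms: lithium hydroxide, [Li+].[OH-]
Why: Saponification of the activated enol lactone (acyl substitution by hydroxide) frees the acid and the C5 enol; under base the vinylogous acid is an enolate, which should protect C3–H from epimerisation, and re-lactonisation is disfavoured because the freed C5–OH is hydrogen-bonded to the C4 carbonyl.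

**Compound list**

1 | (S)-4-benzyl-1,3-oxazolidin-2-one | O=C1OC[C@H](Cc2ccccc2)N1 | starting material
2 | 3-methylbut-2-enoyl chloride | CC(C)=CC(=O)Cl | starting material
3 | (S)-4-benzyl-3-(3-methylbut-2-enoyl)-1,3-oxazolidin-2-one | CC(C)=CC(=O)N1[C@@H](Cc2ccccc2)COC1=O | intermediate
4 | 1-bromo-3-methylbut-2-ene (prenyl bromide) | CC(C)=CCBr | starting material
5 | (S)-4-benzyl-3-[(2S)-5-methyl-2-(prop-1-en-2-yl)hex-4-enoyl]-1,3-oxazolidin-2-one | C=C(C)[C@H](CC=C(C)C)C(=O)N1[C@@H](Cc2ccccc2)COC1=O | intermediate
6 | (S)-lavandulol, (2S)-5-methyl-2-(prop-1-en-2-yl)hex-4-en-1-ol | C=C(C)[C@H](CC=C(C)C)CO | intermediate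
7 | (S)-lavandulyl iodide, (3S)-3-(iodomethyl)-2,6-dimethylhepta-1,5-diene | C=C(C)[C@H](CC=C(C)C)CI | intermediate
8 | 5,7-dihydroxy-2H-chromen-2-one (5,7-dihydroxycoumarin) | O=c1ccc2c(O)cc(O)cc2o1 | starting material
9 | (E)-2-methylbut-2-enoyl chloride (tigloyl chloride) | C/C=C(\C)C(=O)Cl | starting material
10 | 5,7-dihydroxy-8-[(E)-2-methylbut-2-enoyl]-2H-chromen-2-one | C/C=C(\C)C(=O)c1c(O)cc(O)c2ccc(=O)oc12 | intermediate
11 | 5,7-dihydroxy-6-iodo-8-[(E)-2-methylbut-2-enoyl]-2H-chromen-2-one | C/C=C(\C)C(=O)c1c(O)c(I)c(O)c2ccc(=O)oc12 | intermediate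
12 | 6-iodo-5,7-bis(methoxymethoxy)-8-[(E)-2-methylbut-2-enoyl]-2H-chromen-2-one | C/C=C(\C)C(=O)c1c(OCOC)c(I)c(OCOC)c2ccc(=O)oc12 | intermediate
13 | [(2S)-5-methyl-2-(prop-1-en-2-yl)hex-4-en-1-yl]zinc iodide (lavandulylzinc iodide) | C=C(C)[C@H](CC=C(C)C)C[Zn]I | intermediate (not isolated)
14 | 5,7-bis(methoxymethoxy)-6-[(2R)-5-methyl-2-(prop-1-en-2-yl)hex-4-en-1-yl]-8-[(E)-2-methylbut-2-enoyl]-2H-chromen-2-one | C=C(C)[C@H](CC=C(C)C)Cc1c(OCOC)c(C(=O)/C(C)=C/C)c2oc(=O)ccc2c1OCOC | intermediate
15 | phenylboronic acid | OB(O)c1ccccc1 | starting material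
16 | (4R)-5,7-bis(methoxymethoxy)-6-[(2R)-5-methyl-2-(prop-1-en-2-yl)hex-4-en-1-yl]-8-[(E)-2-methylbut-2-enoyl]-4-phenyl-3,4-dihydro-2H-chromen-2-one | C=C(C)[C@H](CC=C(C)C)Cc1c(OCOC)c(C(=O)/C(C)=C/C)c2OC(=O)C[C@H](c3ccccc3)c2c1OCOC | intermediate
17 | (4R)-5,7-dihydroxy-6-[(2R)-5-methyl-2-(prop-1-en-2-yl)hex-4-en-1-yl]-8-[(E)-2-methylbut-2-enoyl]-4-phenyl-3,4-dihydro-2H-chromen-2-one | C=C(C)[C@H](CC=C(C)C)Cc1c(O)c(C(=O)/C(C)=C/C)c2OC(=O)C[C@H](c3ccccc3)c2c1O | intermediate
18 | 3-methylbut-2-en-1-ol (prenol) | CC(C)=CCO | starting material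
19 | di-tert-butyl dicarbonate | CC(C)(C)OC(=O)OC(=O)OC(C)(C)C | starting material
20 | tert-butyl 3-methylbut-2-en-1-yl carbonate | CC(C)=CCOC(=O)OC(C)(C)C | intermediate
21 | (4R,6S)-7-hydroxy-6-[(2R)-5-methyl-2-(prop-1-en-2-yl)hex-4-en-1-yl]-6-(3-methylbut-2-en-1-yl)-8-[(E)-2-methylbut-2-enoyl]-4-phenyl-3,4-dihydro-2H-chromene-2,5(6H)-dione | C=C(C)[C@H](CC=C(C)C)C[C@]1(CC=C(C)C)C(=O)C2=C(OC(=O)C[C@@H]2c3ccccc3)C(C(=O)/C(C)=C/C)=C1O | intermediate
22 | (4R,6S,8R,9S)-8,9-dimethyl-6-[(2R)-5-methyl-2-(prop-1-en-2-yl)hex-4-en-1-yl]-6-(3-methylbut-2-en-1-yl)-4-phenyl-3,4,8,9-tetrahydropyrano[2,3-f]chromene-2,5,10(6H)-trione | C=C(C)[C@H](CC=C(C)C)C[C@]1(CC=C(C)C)C(=O)C2=C(OC(=O)C[C@@H]2c3ccccc3)C4=C1O[C@H](C)[C@H](C)C4=O | intermediate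
23 | (3R)-3-[(2R,3S,8S)-5-hydroxy-2,3-dimethyl-8-[(2R)-5-methyl-2-(prop-1-en-2-yl)hex-4-en-1-yl]-8-(3-methylbut-2-en-1-yl)-4,7-dioxo-3,4,7,8-tetrahydro-2H-chromen-6-yl]-3-phenylpropanoic acid | C=C(C)[C@H](CC=C(C)C)C[C@]1(CC=C(C)C)C(=O)C([C@H](CC(=O)O)c2ccccc2)=C(O)C2=C1O[C@H](C)[C@H](C)C2=O | target

**Summary**

Total step count: 14. Longest linear sequence: 10 steps (steps 1–4, 8–10, 12–14).

Steps most likely to fail:

1. Step 12. What may go wrong is poor discrimination of the two faces of C6 by the ligand (the lavandulyl and benzylic centres are remote), together with stalling, because the dearomatised product is a stronger acid than the starting phenol and can hold the π-prenyl cation as an ion pair or as an O-prenyl enol ether. The fallback sets out from 17 and returns at 21. It replaces π-allyl–palladium control by ion-pair control: prenyl bromide 4, solid Cs2CO3 and N-(9-anthracenylmethyl)cinchonidinium bromide (10 mol %) in toluene at −20 °C should C-alkylate the chiral ammonium phenoxide at C6 (phase-transfer alkylative dearomatisation of an acylphloroglucinol) and give 21 directly, so no new compound arises.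

2. Step 13. What may go wrong is slow addition, because the enolate of the vinylogous acid is a weak oxygen nucleophile and may rest as an unreactive quininium salt, and loss of the cis relationship by base-mediated epimerisation at C3 or by retro-oxa-Michael reaction. The fallback sets out from 16 and returns at 22. It closes ring B on the aromatic phenol, the substrate class on which the quinine cyclisation is established, and dearomatises afterwards. MgBr2·OEt2 in CH2Cl2 at rt should remove only the C7 MOM group, which is chelated to the tigloyl carbonyl, to give (4R)-7-hydroxy-5-(methoxymethoxy)-6-[(2R)-lavandulyl]-8-tigloyl-4-phenylchroman-2-one F1. (−)-Quinine in PhCl should then cyclise this o-tigloylphenol to the aromatic cis-(8R,9S)-dimethylchromanone 5-MOM ether F2. Me3SiOTf/2,2'-bipyridyl should free the C5 phenol F3. The Tsuji–Trost prenylation of step 12 (carbonate 20, same catalyst, used as whichever enantiomer delivers the 6S centre here), now on a single phenol whose two flanks are clearly different, should then give 22.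

3. Step 5. What may go wrong is premature ring closure of the tigloyl phenol and HCl addition across the enone under AlCl3, and incomplete C8 selectivity. The fallback sets out from 8 and returns at 12. It builds the enone after the acylation: AlCl3-mediated acylation with propanoyl chloride should give 5,7-dihydroxy-8-propanoylcoumarin F4; NIS and then MOMCl/iPr2NEt, as in steps 6 and 7, should give the 6-iodo compound F5 and its bis-MOM ether F6; LiN(SiMe3)2 (THF, −78 °C) and acetaldehyde should give the aldol adduct F7 as a diastereomer mixture; and MsCl/Et3N followed by DBU should eliminate it to the (E)-enone 12.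

Further compounds
F0 | step 12 | none | none
F1 | step 13 | (4R)-7-hydroxy-5-(methoxymethoxy)-6-[(2R)-5-methyl-2-(prop-1-en-2-yl)hex-4-en-1-yl]-8-[(E)-2-methylbut-2-enoyl]-4-phenyl-3,4-dihydro-2H-chromen-2-one | C=C(C)[C@H](CC=C(C)C)Cc1c(O)c(C(=O)/C(C)=C/C)c2OC(=O)C[C@H](c3ccccc3)c2c1OCOC
F2 | step 13 | (4R,8R,9S)-5-(methoxymethoxy)-8,9-dimethyl-6-[(2R)-5-methyl-2-(prop-1-en-2-yl)hex-4-en-1-yl]-4-phenyl-3,4,8,9-tetrahydropyrano[2,3-f]chromene-2,10-dione | C=C(C)[C@H](CC=C(C)C)Cc1c2O[C@H](C)[C@H](C)C(=O)c2c4OC(=O)C[C@H](c3ccccc3)c4c1OCOC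
F3 | step 13 | (4R,8R,9S)-5-hydroxy-8,9-dimethyl-6-[(2R)-5-methyl-2-(prop-1-en-2-yl)hex-4-en-1-yl]-4-phenyl-3,4,8,9-tetrahydropyrano[2,3-f]chromene-2,10-dione | C=C(C)[C@H](CC=C(C)C)Cc1c2O[C@H](C)[C@H](C)C(=O)c2c4OC(=O)C[C@H](c3ccccc3)c4c1O
F4 | step 5 | 5,7-dihydroxy-8-propanoyl-2H-chromen-2-one | CCC(=O)c1c(O)cc(O)c2ccc(=O)oc12
F5 | step 5 | 5,7-dihydroxy-6-iodo-8-propanoyl-2H-chromen-2-one | CCC(=O)c1c(O)c(I)c(O)c2ccc(=O)oc12
F6 | step 5 | 6-iodo-5,7-bis(methoxymethoxy)-8-propanoyl-2H-chromen-2-one | CCC(=O)c1c(OCOC)c(I)c(OCOC)c2ccc(=O)oc12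
F7 | step 5 | 8-(3-hydroxy-2-methylbutanoyl)-6-iodo-5,7-bis(methoxymethoxy)-2H-chromen-2-one (mixture of diastereomers) | CC(O)C(C)C(=O)c1c(OCOC)c(I)c(OCOC)c2ccc(=O)oc12
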